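**Strategy.** Drimane numbering is used (ring A: C1–C5, C10; ring B: C5–C10). Ring B carries a tertiary oxygen at C8 next to C9 with its C11 carbon, the 1,3-dioxygen pattern of a 1-silyloxydiene/enoate Diels–Alder adduct. Everything therefore rests on opening ring B across C5–C10 and C8–C9, which turns the decalin into an acyclic, geranate-derived (2E,8E,10Z)-trienoate whose only stereocentre is the C3 carbinol. One thermal intramolecular Diels–Alder reaction closes rings A and B together and sets C5, C8, C9 and C10 from C3 and from the alkene geometries. Hydrogenation, reduction, coumarin etherification and angeloylation finish the synthesis.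

Key step: step 5

Numbering remark: ring compounds are named as drimanes (C3 carbinol, C4 gem-dimethyl, C8 bearing CH3 and oxygen, C9 bearing C11, C10 bearing the angular CH3). In all of them 3-O, 10-CH3, 8-CH3 and C11 lie on one face, and 5-H, 9-H and 8-O on the other.

Assumption: the (R) antipode of SEGPHOS is taken to deliver the (6R) carbinol in step 2, by analogy with the facial preference of related iridium-catalysed carbonyl reverse prenylations. The configuration of 5 would be checked by Mosher ester analysis and the (S) ligand used if the sense proved opposite.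

Step 1
Reactants: 1 methyl geranate [methyl (2E)-3,7-dimethylocta-2,6-dienoate]
Product: 3 methyl (2E)-3-methyl-6-oxohex-2-enoate, via ozonide 2 (not isolated)
Conditions: O3 (1.0 equiv, Sudan Red 7B end point), CH2Cl2, −78 °C; then PPh3, −78 °C → rt
Reagents that add atoms: ozone [O-][O+]=O
Why: Chemoselective ozonolysis, in which the electron-rich trisubstituted 6,7-alkene should react far faster than the conjugated enoate, and phosphine reduction of the ozonide then releases the aldehyde without touching the (2E) geometry.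

Step 2
Reactants: 3 methyl (2E)-3-methyl-6-oxohex-2-enoate; 4 3-methylbuta-1,2-diene
Product: 5 methyl (2E,6R)-6-hydroxy-3,7,7-trimethylnona-2,8-dienoate
Conditions: [Ir(cod)Cl]2 (2.5 mol%), (R)-SEGPHOS (5 mol%), 4-cyano-3-nitrobenzoic acid (10 mol%), Cs2CO3 (20 mol%), iPrOH (2 equiv), toluene, 50 °C
Reagents that add atoms: 3-methylbuta-1,2-diene CC(C)=C=C
Why: Iridium-catalysed transfer-hydrogenative carbonyl reverse prenylation (Krische-type allylation), in which hydrometalation of the allene gives a 1,1-dimethylallyl iridium species that adds through its substituted terminus in a closed chair transition state, so that the gem-dimethyl carbon, the vinyl group and the (6R) carbinol (the future C3, set by the chiral bisphosphine) arise together.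

Step 3
Reactants: 5 methyl (2E,6R)-6-hydroxy-3,7,7-trimethylnona-2,8-dienoate; 6 pent-4-en-2-one
Product: 7 methyl (2E,6R,8E)-6-hydroxy-3,7,7-trimethyl-11-oxododeca-2,8-dienoate
Conditions: second-generation Hoveyda–Grubbs catalyst RuCl2(H2IMes)(=CH-C6H4-2-OiPr) (5 mol%), pent-4-en-2-one (5 equiv), 1,4-benzoquinone (10 mol%), CH2Cl2, 40 °C
Reagents that add atoms: pent-4-en-2-one CC(=O)CC=C
Why: Olefin cross-metathesis, in which the vinyl group next to the quaternary carbon cannot homodimerise and should couple with the excess allyl ketone to the (E)-alkene for steric reasons, while the trisubstituted enoate is inert and benzoquinone suppresses double-bond migration.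

Step 4
Reactants: 7 methyl (2E,6R,8E)-6-hydroxy-3,7,7-trimethyl-11-oxododeca-2,8-dienoate
Product: 9 methyl (2E,6R,8E,10Z)-3,7,7-trimethyl-6,11-bis(triethylsilyloxy)dodeca-2,8,10-trienoate, via silyl ether ketone 8 (not isolated)
Conditions: Et3SiOTf (2.6 equiv), Et3N (4 equiv), CH2Cl2, −78 → 0 °C
Reagents that add atoms: triethylsilyl trifluoromethanesulfonate CC[Si](CC)(CC)OS(=O)(=O)C(F)(F)F
Why: O-Silylation of the carbinol followed by soft enolisation (silyl triflate and amine) of the β,γ-unsaturated ketone at the doubly activated C10 methylene, which should give the conjugated dienol ether in the thermodynamically preferred (10Z) geometry (oxygen cis to the vinyl group) and leave the ester untouched.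

Step 5
Reactants: 9 methyl (2E,6R,8E,10Z)-3,7,7-trimethyl-6,11-bis(triethylsilyloxy)dodeca-2,8,10-trienoate
Product: 10 methyl (3R,5S,8S,9S,10R)-3,8-bis(triethylsilyloxy)drim-6-en-11-oate
Conditions: toluene (0.01 M), BHT (0.1 equiv), 175 °C, sealed tube
Reagents that add atoms: none
Why: A thermal, concerted but asynchronous normal-electron-demand [4+2] cycloaddition (type 1 intramolecular Diels–Alder reaction of a deca-1,3,9-triene, the closest known type being decalin-forming cyclisations of 1-silyloxy dienes onto tethered enoates) joins the nucleophilic diene terminus to the enoate β-carbon (precursor C8–C3 = drimane C5–C10) and the silyloxy-bearing terminus to the α-carbon (precursor C11–C2 = drimane C8–C9), the polarity-matched orientation that the tether also enforces. Ring A closes in the fused mode through the four-atom tether C1–C4 as a chair-like six-membered array, and ring B is the cyclohexene formed by the cycloaddition itself. The trans ring fusion (5-H anti to 10-CH3) should follow from the transition state with the ester endo and the tether exo on the (E)-enoate, favoured by secondary orbital overlap; C9 follows from the (E)-enoate geometry (C11 cis to 10-CH3) and C8 from the (Z)-enol ether geometry, which places the small oxygen inside and the methyl outside the diene so that the oxygen ends up cis to 5-H. The absolute sense at all four new centres is relayed from C3, whose silyloxy group should sit equatorial in the chair-like tether next to the gem-dimethyl carbon. The step needs endo over exo and one diene face over the other. The diene has no hydrogen placed for a 1,5-shift, so it should tolerate the temperature, and any minor (10E) enol ether, with methyl inside, should react more slowly.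

Step 6
Reactants: 10 methyl (3R,5S,8S,9S,10R)-3,8-bis(triethylsilyloxy)drim-6-en-11-oate
Product: 11 methyl (3R,5S,8S,9S,10R)-3,8-bis(triethylsilyloxy)driman-11-oate
Conditions: H2 (3 atm), Pt/C (5 wt%), EtOAc, rt
Reagents that add atoms: none
Why: Heterogeneous hydrogenation of the only C=C bond (the cis-disubstituted C6=C7 alkene) creates no stereocentre, and it is placed here because the coumarin and angelate alkenes introduced later would not survive it.

Step 7
Reactants: 11 methyl (3R,5S,8S,9S,10R)-3,8-bis(triethylsilyloxy)driman-11-oate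
Product: 13 (3R,5S,8S,9R,10R)-drimane-3,8,11-triol, via bis-silyl alcohol 12 (not isolated)
Conditions: LiAlH4, THF, 0 → 40 °C; then 1 M HCl, MeOH/THF, rt
Reagents that add atoms: none
Why: Hydride reduction of the hindered ester to the primary alcohol and acid solvolysis of both triethylsilyl ethers in the same flask, where dilute acid at room temperature should spare the tertiary alcohol and any silyl migration to the new alkoxide is without consequence.

Step 8
Reactants: 13 (3R,5S,8S,9R,10R)-drimane-3,8,11-triol; 14 umbelliferone (7-hydroxy-2H-chromen-2-one)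
Product: 15 7-{[(3R,5S,8S,9R,10R)-3,8-dihydroxydriman-11-yl]oxy}-2H-chromen-2-one
Conditions: PPh3, DIAD, THF, 0 → 45 °C
Reagents that add atoms: umbelliferone Oc1ccc2ccc(=O)oc2c1
Why: Mitsunobu etherification with the acidic phenol (pKa about 8), in which only the primary C11 hydroxyl can be displaced in an SN2 reaction, whereas the secondary hydroxyl next to the gem-dimethyl carbon and the tertiary hydroxyl should not react.

Step 9
Reactants: 15 7-{[(3R,5S,8S,9R,10R)-3,8-dihydroxydriman-11-yl]oxy}-2H-chromen-2-one; 16 angelic acid [(2Z)-2-methylbut-2-enoic acid]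
Product: 18 (2R,4aR,5R,6S,8aS)-6-hydroxy-1,1,4a,6-tetramethyl-5-{[(2-oxo-2H-chromen-7-yl)oxy]methyl}decahydronaphthalen-2-yl (2Z)-2-methylbut-2-enoate, via mixed anhydride 17 (not isolated)
Conditions: 2,4,6-trichlorobenzoyl chloride, Et3N, toluene, rt; then 15, 80 °C
Reagents that add atoms: angelic acid C/C=C(/C)C(=O)O
Why: Yamaguchi-type mixed-anhydride esterification run without a nucleophilic catalyst, which should acylate the equatorial secondary C3 hydroxyl only (the tertiary C8 hydroxyl is inert) and avoid the Z to E isomerisation to the tiglate that DMAP promotes.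

**Compound list**

1 | methyl geranate, methyl (2E)-3,7-dimethylocta-2,6-dienoate | COC(=O)/C=C(\C)CCC=C(C)C | starting material
2 | methyl (2E)-5-(5,5-dimethyl-1,2,4-trioxolan-3-yl)-3-methylpent-2-enoate (ozonide) | COC(=O)/C=C(\C)CCC1OOC(C)(C)O1 | intermediate
3 | methyl (2E)-3-methyl-6-oxohex-2-enoate | COC(=O)/C=C(\C)CCC=O | intermediate
4 | 3-methylbuta-1,2-diene | CC(C)=C=C | starting material
5 | methyl (2E,6R)-6-hydroxy-3,7,7-trimethylnona-2,8-dienoate | COC(=O)/C=C(\C)CC[C@@H](O)C(C)(C)C=C | intermediate
6 | pent-4-en-2-one | CC(=O)CC=C | starting material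
7 | methyl (2E,6R,8E)-6-hydroxy-3,7,7-trimethyl-11-oxododeca-2,8-dienoate | COC(=O)/C=C(\C)CC[C@@H](O)C(C)(C)/C=C/CC(C)=O | intermediate
8 | methyl (2E,6R,8E)-3,7,7-trimethyl-11-oxo-6-(triethylsilyloxy)dodeca-2,8-dienoate | COC(=O)/C=C(\C)CC[C@@H](O[Si](CC)(CC)CC)C(C)(C)/C=C/CC(C)=O | intermediate
9 | methyl (2E,6R,8E,10Z)-3,7,7-trimethyl-6,11-bis(triethylsilyloxy)dodeca-2,8,10-trienoate | COC(=O)/C=C(\C)CC[C@@H](O[Si](CC)(CC)CC)C(C)(C)/C=C/C=C(/C)O[Si](CC)(CC)CC | intermediate
10 | methyl (3R,5S,8S,9S,10R)-3,8-bis(triethylsilyloxy)drim-6-en-11-oate | CC[Si](CC)(CC)O[C@@H]1CC[C@]2(C)[C@H](C=C[C@](C)(O[Si](CC)(CC)CC)[C@H]2C(=O)OC)C1(C)C | intermediate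
11 | methyl (3R,5S,8S,9S,10R)-3,8-bis(triethylsilyloxy)driman-11-oate | CC[Si](CC)(CC)O[C@@H]1CC[C@]2(C)[C@H](CC[C@](C)(O[Si](CC)(CC)CC)[C@H]2C(=O)OC)C1(C)C | intermediate
12 | (3R,5S,8S,9R,10R)-3,8-bis(triethylsilyloxy)driman-11-ol | CC[Si](CC)(CC)O[C@@H]1CC[C@]2(C)[C@H](CC[C@](C)(O[Si](CC)(CC)CC)[C@H]2CO)C1(C)C | intermediate
13 | (3R,5S,8S,9R,10R)-drimane-3,8,11-triol | O[C@@H]1CC[C@]2(C)[C@H](CC[C@](C)(O)[C@H]2CO)C1(C)C | intermediate
14 | umbelliferone, 7-hydroxy-2H-chromen-2-one | Oc1ccc2ccc(=O)oc2c1 | starting material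
15 | 7-{[(3R,5S,8S,9R,10R)-3,8-dihydroxydriman-11-yl]oxy}-2H-chromen-2-one | O[C@@H]1CC[C@]2(C)[C@H](CC[C@](C)(O)[C@H]2COc2ccc3ccc(=O)oc3c2)C1(C)C | intermediate
16 | angelic acid, (2Z)-2-methylbut-2-enoic acid | C/C=C(/C)C(=O)O | starting material
17 | (2Z)-2-methylbut-2-enoic 2,4,6-trichlorobenzoic anhydride | C/C=C(/C)C(=O)OC(=O)c1c(Cl)cc(Cl)cc1Cl | intermediate
18 | (2R,4aR,5R,6S,8aS)-6-hydroxy-1,1,4a,6-tetramethyl-5-{[(2-oxo-2H-chromen-7-yl)oxy]methyl}decahydronaphthalen-2-yl (2Z)-2-methylbut-2-enoate; in drimane numbering (3R,5S,8S,9R,10R) | C/C=C(/C)C(=O)O[C@@H]1CC[C@]2(C)[C@H](CC[C@](C)(O)[C@H]2COc2ccc3ccc(=O)oc3c2)C1(C)C | target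

Total step count: 9. Longest linear sequence: 9 steps (1 to 18).

**Steps most likely to fail**

Step 5. The cycloaddition may be too slow, because the enoate is β,β-disubstituted and the diene carries an inside substituent, so that decomposition competes. The endo/exo (trans/cis fusion) and facial preferences may also erode at 175 °C. Fallback, setting out from 9 and returning at 12: the ester of 9 would be reduced with iBu2AlH (CH2Cl2, −78 °C) to (2E,6R,8E,10Z)-3,7,7-trimethyl-6,11-bis(triethylsilyloxy)dodeca-2,8,10-trien-1-ol F1. Oxidation with MnO2 would give (2E,6R,8E,10Z)-3,7,7-trimethyl-6,11-bis(triethylsilyloxy)dodeca-2,8,10-trienal F2. The far more electrophilic enal should then cyclise under Lewis acid activation (Me2AlCl, CH2Cl2, −78 °C), with a stronger endo preference, to (3R,5S,8S,9S,10R)-3,8-bis(triethylsilyloxy)drim-6-en-11-al F3. This would be reduced at once with NaBH4 to (3R,5S,8S,9R,10R)-3,8-bis(triethylsilyloxy)drim-6-en-11-ol F4, so that loss of silanol from the β-silyloxy aldehyde is avoided. Hydrogenation (H2, Pt/C) would give 12, which the acid treatment of step 7 converts into 13.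

Step 3. Turnover at the vinyl group beside the quaternary carbon may be slow, while the allyl ketone homodimerises or its double bond (or that of the product) migrates into conjugation. Fallback, setting out from 5 and returning at 8: silylation (Et3SiCl, imidazole) would give methyl (2E,6R)-3,7,7-trimethyl-6-(triethylsilyloxy)nona-2,8-dienoate F5. Oxidative cleavage of the terminal alkene, which should be faster than attack on the electron-poor enoate (OsO4 cat., NaIO4, 2,6-lutidine, dioxane/water), would give methyl (2E,6R)-3,7,7-trimethyl-8-oxo-6-(triethylsilyloxy)oct-2-enoate F6. Takai olefination (CrCl2, CHI3, THF) would give methyl (2E,6R,8E)-9-iodo-3,7,7-trimethyl-6-(triethylsilyloxy)nona-2,8-dienoate F7. Migita–Kosugi alkenylation of the tin enolate of acetone (isopropenyl acetate, Bu3SnOMe, PdCl2[P(o-tolyl)3]2, toluene, 100 °C) would then form the C–C bond to the ketone carbon chain and deliver 8, which is enolised as in step 4.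

Step 8. Displacement at the β-branched C11 carbon by the phenoxide may be too slow, so that the oxyphosphonium intermediate is diverted (elimination, or attack by the neighbouring C8 hydroxyl). Fallback, setting out from 12 (isolated by leaving out the acid treatment in step 7) and returning at 15: the aryl–oxygen bond would be made instead of the alkyl–oxygen bond. Buchwald–Hartwig etherification of the single free alcohol with 7-bromo-2H-chromen-2-one (Pd2(dba)3, tBuBrettPhos, Cs2CO3, toluene, 90 °C) would give 7-{[(3R,5S,8S,9R,10R)-3,8-bis(triethylsilyloxy)driman-11-yl]oxy}-2H-chromen-2-one F8. Desilylation with HF·pyridine in THF would give 15.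

Further compounds
F1 | step 5 | (2E,6R,8E,10Z)-3,7,7-trimethyl-6,11-bis(triethylsilyloxy)dodeca-2,8,10-trien-1-ol | OC/C=C(\C)CC[C@@H](O[Si](CC)(CC)CC)C(C)(C)/C=C/C=C(/C)O[Si](CC)(CC)CC
F2 | step 5 | (2E,6R,8E,10Z)-3,7,7-trimethyl-6,11-bis(triethylsilyloxy)dodeca-2,8,10-trienal | O=C/C=C(\C)CC[C@@H](O[Si](CC)(CC)CC)C(C)(C)/C=C/C=C(/C)O[Si](CC)(CC)CC
F3 | step 5 | (3R,5S,8S,9S,10R)-3,8-bis(triethylsilyloxy)drim-6-en-11-al | CC[Si](CC)(CC)O[C@@H]1CC[C@]2(C)[C@H](C=C[C@](C)(O[Si](CC)(CC)CC)[C@H]2C=O)C1(C)C
F4 | step 5 | (3R,5S,8S,9R,10R)-3,8-bis(triethylsilyloxy)drim-6-en-11-ol | CC[Si](CC)(CC)O[C@@H]1CC[C@]2(C)[C@H](C=C[C@](C)(O[Si](CC)(CC)CC)[C@H]2CO)C1(C)C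
F5 | step 3 | methyl (2E,6R)-3,7,7-trimethyl-6-(triethylsilyloxy)nona-2,8-dienoate | COC(=O)/C=C(\C)CC[C@@H](O[Si](CC)(CC)CC)C(C)(C)C=C
F6 | step 3 | methyl (2E,6R)-3,7,7-trimethyl-8-oxo-6-(triethylsilyloxy)oct-2-enoate | COC(=O)/C=C(\C)CC[C@@H](O[Si](CC)(CC)CC)C(C)(C)C=O
F7 | step 3 | methyl (2E,6R,8E)-9-iodo-3,7,7-trimethyl-6-(triethylsilyloxy)nona-2,8-dienoate | COC(=O)/C=C(\C)CC[C@@H](O[Si](CC)(CC)CC)C(C)(C)/C=C/I
F8 | step 8 | 7-{[(3R,5S,8S,9R,10R)-3,8-bis(triethylsilyloxy)driman-11-yl]oxy}-2H-chromen-2-one | CC[Si](CC)(CC)O[C@@H]1CC[C@]2(C)[C@H](CC[C@](C)(O[Si](CC)(CC)CC)[C@H]2COc2ccc3ccc(=O)oc3c2)C1(C)C
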